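Amounts first, since you wanted a quick number. Friday's flask was charged with 0.400 M of J against 3.60 M of Z, so J was the limiting reagent. By the overall equation each E made had taken one J, so c_J left was the charge minus c_E. That balance let me test your hunch that so much Z would carry J to the end.

| flask | J | Z | time |
|---|---|---|---|
| Wednesday's | 0.800 M | 1.20 M |  |
| Tuesday's | 0.400 M | 0.800 M |  |
| Thursday's | 2.40 M | 1.20 M |  |
| Saturday's | 0.800 M | 1.80 M |  |
| Friday's | 0.400 M | 3.60 M | 16 min |

| run | time / min | [E] / M |
|---|---|---|
| Wednesday's run | 2.0 | 0.1485 |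
| Wednesday's run | 4.0 | 0.2562 |
| Wednesday's run | 6.0 | 0.3273 |
| Wednesday's run | 8.0 | 0.3764 |
| Wednesday's run | 10 | 0.4127 |
| Wednesday's run | 12 | 0.4322 |
| Wednesday's run | 14 | 0.4486 |
| Wednesday's run | 16 | 0.4593 |
| Tuesday's run | 2.0 | 0.0625 |
| Tuesday's run | 4.0 | 0.1040 |
| Tuesday's run | 6.0 | 0.1401 |
| Tuesday's run | 8.0 | 0.1683 |
| Tuesday's run | 10 | 0.1864 |
| Tuesday's run | 12 | 0.2024 |
| Tuesday's run | 14 | 0.2195 |
| Tuesday's run | 16 | 0.2269 |
| Thursday's run | 2.0 | 0.4024 |
| Thursday's run | 4.0 | 0.6203 |
| Thursday's run | 6.0 | 0.7301 |
| Thursday's run | 8.0 | 0.7822 |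
| Thursday's run | 10 | 0.8082 |
| Thursday's run | 12 | 0.8199 |
| Thursday's run | 14 | 0.8215 |
| Thursday's run | 16 | 0.8157 |
| Saturday's run | 2.0 | 0.1939 |
| Saturday's run | 4.0 | 0.3209 |
| Saturday's run | 6.0 | 0.4079 |
| Saturday's run | 8.0 | 0.4563 |
| Saturday's run | 10 | 0.4972 |
| Saturday's run | 12 | 0.5134 |
| Saturday's run | 14 | 0.5268 |
| Saturday's run | 16 | 0.5387 |

(standard deviation of a reading: 0.002 M)

- how the opening rate goes with [J] round the charge of the Wednesday's run: the exponent of the rate at two percent of J gone to E (one fixed amount of E, the same in the runs compared)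
- how the opening rate goes with [Z] round the charge of the Wednesday's run: the exponent of the rate at two percent of J gone to E
- E in the Friday's run at 16 min, as a share of the J charged

- Overall: J + Z -> E.
- Constant volume, constant temperature.
- A reading of a species includes what of it is bound.
- "The second partner" is Z.
- An order is taken over about fifteen percent of the charge, up and down.

Saturday's run over its first 2.0 min gave 0.139 min⁻¹ for what I called the spent-J constant k_J: the natural logarithm of c_J charged over c_J left, divided by the time. Tuesday's run gave 0.0849 min⁻¹ over the same opening. Those two runs differed in the J charged as well as in the Z charged; setting the J aside as my own assumption, I had k_J going as c_Z to the power 0.605. Friday's c_Z was twice Saturday's, so I took 0.211 min⁻¹ as Friday's opening k_J.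

But k_J did not hold. Tuesday's run, with Friday's charge of J, kept 0.616 of its opening value when reckoned over the whole 16 min. I applied that share to Friday's flask and got a mean k_J of 0.130 min⁻¹, hence E at 16 min of 87.5% of the J charged. So I did not expect the end.

The forecast said 85%, lower than my figure, with exponents of 0.95 for J and 0.7 for Z, and it read in the runs that “Z partly saturates”.

Friday's flask gave 86.8%, and round the charge of Wednesday's run the exponents were 1.0 for J and 0.74 for Z.

    J + Z ⇌ E + G (0.1500 M⁻¹ min⁻¹, 0.07440 M⁻¹ min⁻¹)
    2 Z ⇌ Z2, settled at all times (0.4130 M⁻¹)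
    Z → Jy (0.02820 min⁻¹)

A power-law fit, with a root-mean-square residual of 27 times the scatter, had given Friday's flask 98.3%, higher than the result. Put back into k_J, Friday's result is a mean of 0.127 min⁻¹ over 16 min. Tuesday's opening k_J of 0.0849 min⁻¹ put half of its J charged at 8.16 min, and Tuesday's run came to half later, at 11.6 min.

The runs were generated by integration with constants of no real substance, and the scatter is random.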